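Ring B is traced back to an achiral p-quinol (4-alkyl-4-hydroxy-3,5-dimethylcyclohexa-2,5-dienone): its carbonyl is C6, its methyl-bearing β-carbons are C10 and C8, and the carbinol carbon is C9, sp2 in the target. Esterifying the C9 hydroxyl with a β-keto acid carrying an isobutenyl ketone (C1–C4) sets up a catalytic asymmetric tethered double Michael reaction: C1 adds to C10 (closing a temporary γ-lactone and desymmetrising the dienone), then the C5 enolate adds to C4, closing ring A. Reductive expulsion of the C9 carboxylate later creates the C8=C9 alkene and unmasks a β-keto acid that decarboxylates.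

Key step: step 7

Remarks and assumptions
- Labdane numbering is used throughout: ring A is C1–C5 and C10, ring B is C5–C10, C9 carries the side chain C11–C15. α and β refer to the usual drawing with the C10 methyl β.
- (E)-3-Methylpent-2-en-4-yn-1-ol is assumed to be bought as the pure E isomer.
- The pseudoenantiomer of the cinchona-derived ammonium salt that leads to the C10 configuration shown is assigned by a test reaction.

Step 1
Reactants: 1 (E)-3-methylpent-2-en-4-yn-1-ol
Product: 2 (E)-triisopropyl[(3-methylpent-2-en-4-yn-1-yl)oxy]silane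
Conditions: TIPSCl, imidazole, CH2Cl2, 0 °C to rt
Reagents that add atoms: triisopropylsilyl chloride, CC(C)[Si](Cl)(C(C)C)C(C)C
Why: O-Silylation of the primary allylic alcohol should be clean, and the bulky triisopropylsilyl ether is chosen to survive base, hypervalent iodine, SmI2, acetic acid and dissolving metal later on.

Step 2
Reactants: 2 (E)-triisopropyl[(3-methylpent-2-en-4-yn-1-yl)oxy]silane
Product: 3 (E)-triisopropyl[(3-methylpenta-2,4-dien-1-yl)oxy]silane
Conditions: H2 (1 atm), Pd on CaCO3 poisoned with Pb(OAc)2, quinoline, hexane, rt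
Reagents that add atoms: none
Why: Alkyne semihydrogenation over poisoned palladium should stop at the 1,3-diene and leave the trisubstituted E alkene untouched.

Step 3
Reactants: 3 (E)-triisopropyl[(3-methylpenta-2,4-dien-1-yl)oxy]silane; 4 4-bromo-3,5-dimethylphenol
Product: 6 3,5-dimethyl-4-[(E)-3-methyl-5-(triisopropylsilyloxy)pent-3-enyl]phenol, via alkylborane 5 (not isolated)
Conditions: 9-BBN, THF, 0 °C to rt; then Pd(OAc)2 (3 mol %), 2-dicyclohexylphosphino-2',6'-dimethoxybiphenyl, K3PO4, THF/H2O, 65 °C
Reagents that add atoms: 9-borabicyclo[3.3.1]nonane, B1C2CCCC1CCC2 (its boron unit is held only in 5)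
Why: Anti-Markovnikov hydroboration with 9-BBN should occur only at the monosubstituted vinyl terminus, and the B-alkyl Suzuki–Miyaura coupling with a biaryl dialkylphosphine ligand should tolerate the two ortho methyl groups and the free phenol.

Step 4
Reactants: 6 3,5-dimethyl-4-[(E)-3-methyl-5-(triisopropylsilyloxy)pent-3-enyl]phenol
Product: 7 4-hydroxy-3,5-dimethyl-4-[(E)-3-methyl-5-(triisopropylsilyloxy)pent-3-enyl]cyclohexa-2,5-dienone (achiral p-quinol)
Conditions: PhI(OAc)2, MeCN/H2O (3:1), 0 °C
Reagents that add atoms: water, O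
Why: Oxidative dearomatisation of a para-alkylphenol with PhI(OAc)2 should be trapped by water at the substituted para carbon (C9), giving a symmetric p-quinol with no stereocenter.

Step 5
Reactants: 8 2,2-dimethyl-1,3-dioxane-4,6-dione (Meldrum's acid); 9 3-methylbut-2-enoyl chloride
Product: 10 5-(1-hydroxy-3-methylbut-2-enylidene)-2,2-dimethyl-1,3-dioxane-4,6-dione
Conditions: pyridine, CH2Cl2, 0 °C to rt
Reagents that add atoms: none
Why: C-Acylation of the acidic methylene of 8 by the acid chloride is a standard route to an acylketene precursor.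

Step 6
Reactants: 7 p-quinol; 10 acylated dioxanedione
Product: 12 p-quinol 5-methyl-3-oxohex-4-enoate (ester of 7 at the C9 oxygen), via acylketene 11 (not isolated)
Conditions: toluene, 90 °C
Reagents that add atoms: none
Why: Thermal retro-[4+2] fragmentation of 10 releases acetone and CO2 and gives an acylketene that should acylate even the hindered tertiary quinol hydroxyl under neutral conditions (acylketene esterification) without touching the dienone.

Step 7
Reactants: 12 p-quinol β-keto ester
Product: 15 trans-fused tricyclic keto lactone (C2 and C6 ketones; C7=C8; 5α-H; 10β-methyl; γ-lactone from a C1α carboxyl to the C9α oxygen), via mono-Michael lactone 13 (not isolated), via cis-fused tricyclic lactone 14 (not isolated)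
Conditions: N-(9-anthracenylmethyl)-O-allylcinchoninium or -cinchonidinium bromide (10 mol %, pseudoenantiomer giving 15), Cs2CO3 (20 mol %), toluene (dilute), −20 °C to rt; then DBU (3 equiv), 70 °C
Reagents that add atoms: none
Why: The ammonium enolate of the β-keto ester adds through C1 to C10 of the dienone and the C5 enolate so formed adds to C4 of the β,β-dimethyl enone, a tethered anionic double Michael reaction (formal [4+2]); the closest known reaction types are the carbonate-mediated double Michael annulation of vinyl-ketone β-keto esters with cyclohexenones and the catalytic desymmetrisation of p-quinol-derived cyclohexadienones by a tethered carbon acid. The temporary γ-lactone closes 5-exo-trig and ring A closes 6-endo-trig. C10 is set by the chiral ion pair, which chooses between the enantiotopic methyl-bearing β-carbons C10 and C8; C9 is set by the tether, which can deliver C1 only to the face that carries the C9 oxygen (cis-fused lactone); C1 is epimerisable and should settle with its hydrogen cis to the C10 methyl. C5 is first formed cis to the C10 methyl (axial attack of C4 on the enolate) and is then equilibrated by DBU through the C5 enolate to the trans-fused decalin, in which both ring A bonds are equatorial on ring B and the lactone spans the syn-axial C1 and C9 positions. The step needs C-attack at C10 in preference to intermolecular addition and needs ring A to close before retro-Michael opening erodes the enantiomeric excess; the two-atom ester tether, the dilution and the position of the nascent C5 enolate next to the tethered enone should secure this.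

Step 8
Reactants: 15 trans-fused tricyclic keto lactone
Product: 17 15-(triisopropylsilyloxy)labda-8,13E-diene-2,6-dione (5α-H), via β-keto acid 16 (not isolated)
Conditions: SmI2 (2.2 equiv), THF/MeOH, −78 °C; pH 4 buffer; then toluene, 70 °C
Reagents that add atoms: none
Why: SmI2 should reduce the enone to a ketyl that expels the γ-carboxylate (reductive elimination of a γ-acyloxy enone), kinetic protonation of the samarium dienolate at C7 gives the β,γ-unsaturated ketone with the C8=C9 double bond, and the freed β-keto acid loses CO2 on warming (decarboxylation), which removes the C9 and C1 stereocenters while C5 and C10 are untouched.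

Step 9
Reactants: 17 15-(triisopropylsilyloxy)labda-8,13E-diene-2,6-dione
Product: 18 7α-hydroxy-15-(triisopropylsilyloxy)labda-8,13E-diene-2,6-dione
Conditions: KN(SiMe3)2 (1.0 equiv), THF, −78 to −40 °C; 2-(phenylsulfonyl)-3-phenyloxaziridine, −78 °C; aq. NH4Cl
Reagents that add atoms: 2-(phenylsulfonyl)-3-phenyloxaziridine, O=S(=O)(c1ccccc1)N1OC1c1ccccc1
Why: Enolate α-hydroxylation with an N-sulfonyloxaziridine: the C7 hydrogens are both α to the C6 ketone and allylic, so one equivalent of base under equilibrating conditions should give the extended dienolate, which is oxidised at C7 from the α-face, anti to the axial C10 methyl (axial attack), to set 7α.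

Step 10
Reactants: 18 7α-hydroxy-15-(triisopropylsilyloxy)labda-8,13E-diene-2,6-dione
Product: 19 6β,7α-dihydroxy-15-(triisopropylsilyloxy)labda-8,13E-dien-2-one
Conditions: Me4NBH(OAc)3, MeCN/AcOH (1:1), −20 °C
Reagents that add atoms: none
Why: Hydroxyl-directed triacetoxyborohydride reduction: hydride is delivered from boron bound to the 7α oxygen to the α-face of C6, the face that is also free of the syn-axial C10 and C4 methyls, which sets 6β-OH trans to 7α-OH, while the isolated C2 ketone is not reduced by this reagent.

Step 11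
Reactants: 19 6β,7α-dihydroxy-15-(triisopropylsilyloxy)labda-8,13E-dien-2-one
Product: 20 15-(triisopropylsilyloxy)labda-8,13E-diene-2α,6β,7α-triol
Conditions: Li, NH3(l)/THF, tBuOH, −78 °C; then NH4Cl
Reagents that add atoms: none
Why: Dissolving-metal reduction of a ketone gives the thermodynamically preferred carbinol, here the equatorial 2α-alcohol, because the axial 2β-alkoxide would be syn-axial to the C10 and C4β methyls, whereas hydride reagents would attack from the open α-face and give the wrong epimer.

Step 12
Reactants: 20 15-(triisopropylsilyloxy)labda-8,13E-diene-2α,6β,7α-triol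
Product: 21 2α,6β,7α-triacetoxy-15-(triisopropylsilyloxy)labda-8,13E-diene
Conditions: Ac2O, DMAP, Et3N, CH2Cl2, 40 °C
Reagents that add atoms: acetic anhydride, CC(=O)OC(C)=O
Why: DMAP-catalysed acylation should esterify the equatorial C2, the allylic C7 and, with warming, the hindered axial C6 hydroxyl, while the primary alcohol stays masked as its silyl ether.

Step 13
Reactants: 21 2α,6β,7α-triacetoxy-15-(triisopropylsilyloxy)labda-8,13E-diene
Product: 22 2α,6β,7α-triacetoxylabda-8,13E-dien-15-ol (CNP0305346.2)
Conditions: HF·pyridine, THF/pyridine, 0 °C to rt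
Reagents that add atoms: none
Why: Fluoride-mediated desilylation under buffered conditions should free the primary allylic alcohol without acetate migration or cleavage.

Compound list
1 | (E)-3-methylpent-2-en-4-yn-1-ol | C#C/C(C)=C/CO | starting material
2 | (E)-triisopropyl[(3-methylpent-2-en-4-yn-1-yl)oxy]silane | C#C/C(C)=C/CO[Si](C(C)C)(C(C)C)C(C)C | intermediate
3 | (E)-triisopropyl[(3-methylpenta-2,4-dien-1-yl)oxy]silane | C=C/C(C)=C/CO[Si](C(C)C)(C(C)C)C(C)C | intermediate
4 | 4-bromo-3,5-dimethylphenol | Cc1cc(O)cc(C)c1Br | starting material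
5 | 9-[(E)-3-methyl-5-(triisopropylsilyloxy)pent-3-enyl]-9-borabicyclo[3.3.1]nonane (not isolated) | C1CCC2CCCC1B2CC/C(C)=C/CO[Si](C(C)C)(C(C)C)C(C)C | intermediate
6 | 3,5-dimethyl-4-[(E)-3-methyl-5-(triisopropylsilyloxy)pent-3-enyl]phenol | Cc1cc(O)cc(C)c1CC/C(C)=C/CO[Si](C(C)C)(C(C)C)C(C)C | intermediate
7 | 4-hydroxy-3,5-dimethyl-4-[(E)-3-methyl-5-(triisopropylsilyloxy)pent-3-enyl]cyclohexa-2,5-dienone (achiral p-quinol) | CC1=CC(=O)C=C(C)C1(O)CC/C(C)=C/CO[Si](C(C)C)(C(C)C)C(C)C | intermediate
8 | 2,2-dimethyl-1,3-dioxane-4,6-dione (Meldrum's acid) | CC1(C)OC(=O)CC(=O)O1 | starting material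
9 | 3-methylbut-2-enoyl chloride | CC(C)=CC(Cl)=O | starting material
10 | 5-(1-hydroxy-3-methylbut-2-enylidene)-2,2-dimethyl-1,3-dioxane-4,6-dione | CC(C)=CC(O)=C1C(=O)OC(C)(C)OC1=O | intermediate
11 | (3-methylbut-2-enoyl)ketene (not isolated) | CC(C)=CC(=O)C=C=O | intermediate
12 | 3,5-dimethyl-1-[(E)-3-methyl-5-(triisopropylsilyloxy)pent-3-enyl]-4-oxocyclohexa-2,5-dienyl 5-methyl-3-oxohex-4-enoate | CC(C)=CC(=O)CC(=O)OC1(CC/C(C)=C/CO[Si](C(C)C)(C(C)C)C(C)C)C(C)=CC(=O)C=C1C | intermediate
13 | mono-Michael adduct (not isolated): γ-lactone (C9α-O–CO–C1) cis-fused at C9–C10 to the 6-oxocyclohex-7-ene ring B; 10β-methyl; C1 (H β) carries the 3-methylbut-2-enoyl group; side chain on C9β | CC(C)=CC(=O)[C@@H]1C(=O)O[C@]2(CC/C(C)=C/CO[Si](C(C)C)(C(C)C)C(C)C)C(C)=CC(=O)C[C@]12C | intermediate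
14 | cis-fused tricyclic keto lactone (not isolated): as 15 but 5β-H | O=C1CC(C)(C)[C@H]2C(=O)C=C(C)[C@@]3(CC/C(C)=C/CO[Si](C(C)C)(C(C)C)C(C)C)OC(=O)[C@@H]1[C@@]23C | intermediate
15 | trans-fused tricyclic keto lactone: labdane rings A and B with C2=O, C6=O, C7=C8, 5α-H, 10β-methyl, γ-lactone from the C1α carboxyl to C9α-O, side chain on C9β | O=C1CC(C)(C)[C@@H]2C(=O)C=C(C)[C@@]3(CC/C(C)=C/CO[Si](C(C)C)(C(C)C)C(C)C)OC(=O)[C@@H]1[C@@]23C | intermediate
16 | 1α-carboxy-15-(triisopropylsilyloxy)labda-8,13E-diene-2,6-dione (β-keto acid, not isolated) | O=C1CC(C)(C)[C@@H]2C(=O)CC(C)=C(CC/C(C)=C/CO[Si](C(C)C)(C(C)C)C(C)C)[C@@]2(C)[C@H]1C(O)=O | intermediate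
17 | 15-(triisopropylsilyloxy)labda-8,13E-diene-2,6-dione (5α-H, 10β-methyl) | O=C1CC(C)(C)[C@@H]2C(=O)CC(C)=C(CC/C(C)=C/CO[Si](C(C)C)(C(C)C)C(C)C)[C@@]2(C)C1 | intermediate
18 | 7α-hydroxy-15-(triisopropylsilyloxy)labda-8,13E-diene-2,6-dione | O=C1CC(C)(C)[C@@H]2C(=O)[C@@H](O)C(C)=C(CC/C(C)=C/CO[Si](C(C)C)(C(C)C)C(C)C)[C@@]2(C)C1 | intermediate
19 | 6β,7α-dihydroxy-15-(triisopropylsilyloxy)labda-8,13E-dien-2-one | O=C1CC(C)(C)[C@@H]2[C@H](O)[C@@H](O)C(C)=C(CC/C(C)=C/CO[Si](C(C)C)(C(C)C)C(C)C)[C@@]2(C)C1 | intermediate
20 | 15-(triisopropylsilyloxy)labda-8,13E-diene-2α,6β,7α-triol | O[C@H]1CC(C)(C)[C@@H]2[C@H](O)[C@@H](O)C(C)=C(CC/C(C)=C/CO[Si](C(C)C)(C(C)C)C(C)C)[C@@]2(C)C1 | intermediate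
21 | 2α,6β,7α-triacetoxy-15-(triisopropylsilyloxy)labda-8,13E-diene | CC(=O)O[C@H]1CC(C)(C)[C@@H]2[C@H](OC(C)=O)[C@@H](OC(C)=O)C(C)=C(CC/C(C)=C/CO[Si](C(C)C)(C(C)C)C(C)C)[C@@]2(C)C1 | intermediate
22 | 2α,6β,7α-triacetoxylabda-8,13E-dien-15-ol (CNP0305346.2) | CC(=O)O[C@H]1CC(C)(C)[C@@H]2[C@H](OC(C)=O)[C@@H](OC(C)=O)C(C)=C(CC/C(C)=C/CO)[C@@]2(C)C1 | target

Total step count: 13. Longest linear sequence: 12 steps (steps 1–4 and 6–13; step 5 is a one-step branch).

Steps most likely to fail

Step 7. The first Michael addition is reversible, so the enantiomeric excess may erode through retro-Michael opening of the lactone, and the sequence may stall at the stabilised β-keto lactone enolate before ring A closes. The fallback replaces the anionic cascade by a neutral, Lewis-acid-catalysed cycloaddition. It sets out from 12: O-silylation (TBSOTf, Et3N, CH2Cl2, −78 °C) should give the (Z)-silyl dienol ether F1. A chiral cationic oxazaborolidine (the triflimide salt of the protonated B-o-tolyl oxazaborolidine derived from diphenylprolinol, enantiomer chosen for F2 as shown, CH2Cl2, −78 to −20 °C) would activate the dienone carbonyl for an intramolecular Diels–Alder reaction (or its stepwise Mukaiyama–Michael/Michael equivalent), which is irreversible and should give the silyl enol ether cycloadduct F2. Dilute HCl in THF at 0 °C would remove the silyl group to give 14, which is equilibrated with DBU as in the second stage of step 7, so the fallback comes back to the route at 15.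

Step 9. Enolisation may occur in part at the C2 ketone, leading to hydroxylation at C1 or C3, or the oxidant may attack the γ-carbon C9 of the dienolate. The fallback blocks the competing ketone. It sets out from 17: the unhindered C2 ketone alone should be ketalised (1,2-bis(trimethylsilyloxy)ethane, TMSOTf cat., CH2Cl2, −78 °C) to give the C2 dioxolane F3. C6 is then the only enolisable ketone, so KN(SiMe3)2 and the oxaziridine should give the 7α-hydroxy ketal F4. Pyridinium p-toluenesulfonate in wet acetone would remove the ketal, and the fallback comes back to the route at 18.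

Step 11. Electron transfer may also cleave the allylic C7–O bond once the 7α-hydroxyl is in place, giving a deoxygenated by-product. The fallback moves the dissolving-metal reduction ahead of the C7 oxygenation. It sets out from 17: one equivalent of KN(SiMe3)2 should convert the C6 ketone to its dienolate, which is inert to electron transfer, and Li in NH3/tBuOH then reduces only C2; NH4Cl protonates the dienolate at C7 to give the 2α-hydroxy β,γ-enone F5. KN(SiMe3)2 (2.1 equiv) and the oxaziridine should then give the 2α,7α-dihydroxy ketone F6, in which no second ketone competes. Me4NBH(OAc)3 reduction of C6 as in step 10 brings the fallback back to the route at 20.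

Further compounds
F1 | step 7 | (Z)-tert-butyldimethylsilyl dienol ether of ester 12 | CC(C)=C/C(O[Si](C)(C)C(C)(C)C)=C/C(=O)OC1(CC/C(C)=C/CO[Si](C(C)C)(C(C)C)C(C)C)C(C)=CC(=O)C=C1C
F2 | step 7 | cis-fused cycloadduct, C2 tert-butyldimethylsilyl enol ether (C2=C3) of 14 | CC(C)(C)[Si](C)(C)OC1=CC(C)(C)[C@H]2C(=O)C=C(C)[C@@]3(CC/C(C)=C/CO[Si](C(C)C)(C(C)C)C(C)C)OC(=O)[C@@H]1[C@@]23C
F3 | step 9 | C2 ethylene ketal of 17 | O1CCOC12CC(C)(C)[C@@H]3C(=O)CC(C)=C(CC/C(C)=C/CO[Si](C(C)C)(C(C)C)C(C)C)[C@@]3(C)C2
F4 | step 9 | 7α-hydroxy C2 ethylene ketal | O1CCOC12CC(C)(C)[C@@H]3C(=O)[C@@H](O)C(C)=C(CC/C(C)=C/CO[Si](C(C)C)(C(C)C)C(C)C)[C@@]3(C)C2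
F5 | step 11 | 2α-hydroxy-15-(triisopropylsilyloxy)labda-8,13E-dien-6-one | O[C@H]1CC(C)(C)[C@@H]2C(=O)CC(C)=C(CC/C(C)=C/CO[Si](C(C)C)(C(C)C)C(C)C)[C@@]2(C)C1
F6 | step 11 | 2α,7α-dihydroxy-15-(triisopropylsilyloxy)labda-8,13E-dien-6-one | O[C@H]1CC(C)(C)[C@@H]2C(=O)[C@@H](O)C(C)=C(CC/C(C)=C/CO[Si](C(C)C)(C(C)C)C(C)C)[C@@]2(C)C1
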